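**Plan**

1. Ring numbering of the target: C1 (ester carbinol), C2=C3, C4 (free carbinol), C5 (CMe2), C6–C8 (three CH2), C9=C10, C11. Cuts in retrosynthetic order: C4–OH back to the C4 ketone; the aryl ester C–O at C1; the ring bond C6–C7; the acyclic bond C1–C2; each trisubstituted alkene back to an alkyne.
2. Enabling feature: C4 (carbinol), C5 (quaternary, gem-dimethyl) and C6 (CH2) are the ring-opened form of a 2,2-dimethylcyclopropanol whose three ring atoms are C4, C5 and C6. Opening its C4–C6 bond on a metal makes C6 a ketone homoenolate that has no β-hydrogen (C5 is quaternary) and can capture C7.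
3. Forward: siloxycyclopropyl alkyne 5 and aldehyde 9 are joined at C1–C2 by hydrozirconation/zinc transmetalation. The only ring, the 11-membered carbocycle, is closed in step 12 by palladium-catalysed strain-release alkylation of the cyclopropanol with the tethered primary bromide.
4. Stereochemistry: both E alkenes come from syn carbo-/hydrometalation of alkynes; C1 (R) from CBS reduction of the acyclic enone 13; C4 (R) from CBS reduction of the macrocyclic enone 23. The cyclopropane carbinol centre is carried as a mixture and erased in step 12.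
5. The aryl ester is put on after ring closure so that no allylic ester meets zerovalent palladium; the phenol is unmasked last.

Key step: step 12

Remark: the cyclopropane carbinol carbon in 5 and 10–18 is carried in both configurations (diastereomer mixtures from 12 on), because it becomes the ketone carbon in step 12. Compounds 1, 2, 6 and 22 and 2-butynal diethyl acetal are taken as purchasable.

**Route**

Step 1
Reactants: 1 1-propynylmagnesium bromide; 2 N-methoxy-N-methylisobutyramide
Product: 3 2-methylhex-4-yn-3-one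
Conditions: THF, −78 °C to 0 °C; aq. NH4Cl
Reagents that add atoms: none
Why: Weinreb ketone synthesis, in which the stable magnesium chelate of the tetrahedral adduct stops the addition at the ketone stage.

Step 2
Reactants: 3 2-methylhex-4-yn-3-one
Product: 4 triethyl[(2-methylhex-2-en-4-yn-3-yl)oxy]silane
Conditions: TESOTf, Et3N, CH2Cl2, −78 °C to 0 °C
Reagents that add atoms: triethylsilyl trifluoromethanesulfonate CC[Si](CC)(CC)OS(=O)(=O)C(F)(F)F
Why: Soft enolisation with O-silylation should give a single silyl enol ether, because the isopropyl methine is the only α-hydrogen of the ynone.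

Step 3
Reactants: 4 triethyl[(2-methylhex-2-en-4-yn-3-yl)oxy]silane
Product: 5 {[2,2-dimethyl-1-(prop-1-yn-1-yl)cyclopropyl]oxy}triethylsilane (racemic)
Conditions: Et2Zn, CH2I2, CH2Cl2, 0 °C to rt
Reagents that add atoms: diiodomethane ICI
Why: Simmons–Smith cyclopropanation (Furukawa variant), in which the electrophilic zinc carbenoid should add to the electron-rich enol ether C=C and not to the alkyne, building the future C4–C5–C6 unit as a siloxycyclopropane.

Step 4
Reactants: 6 tert-butyl(but-3-yn-1-yloxy)dimethylsilane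
Product: 8 (E)-6-[(tert-butyldimethylsilyl)oxy]-4-methylhex-3-en-1-ol, via alkenylalane 7 (not isolated)
Conditions: AlMe3, Cp2ZrCl2 (25 mol %), CH2Cl2, 0 °C to rt; n-BuLi, THF/hexane, −78 °C; ethylene oxide, −78 °C to rt; aqueous potassium sodium tartrate
Reagents that add atoms: trimethylaluminium C[Al](C)C; ethylene oxide C1CO1
Why: Negishi zirconium-catalysed carboalumination adds Me and Al syn (methyl to the internal carbon) and so fixes the E trisubstituted C9=C10 alkene, and the derived alanate opens ethylene oxide with retention of alkene geometry.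

Step 5
Reactants: 8 (E)-6-[(tert-butyldimethylsilyl)oxy]-4-methylhex-3-en-1-ol
Product: 9 (E)-6-[(tert-butyldimethylsilyl)oxy]-4-methylhex-3-enal
Conditions: Dess–Martin periodinane, NaHCO3, CH2Cl2, 0 °C; used at once
Reagents that add atoms: none
Why: Buffered Dess–Martin oxidation should give the β,γ-unsaturated aldehyde without moving the alkene into conjugation.

Step 6
Reactants: 5 {[2,2-dimethyl-1-(prop-1-yn-1-yl)cyclopropyl]oxy}triethylsilane; 9 (E)-6-[(tert-butyldimethylsilyl)oxy]-4-methylhex-3-enal
Product: 12 (1E,5E)-8-[(tert-butyldimethylsilyl)oxy]-1-[2,2-dimethyl-1-(triethylsilyloxy)cyclopropyl]-2,6-dimethylocta-1,5-dien-3-ol (stereoisomer mixture at C3 and at the cyclopropane carbon), via alkenylzirconocene chloride 10 (not isolated), via alkenylmethylzinc 11 (not isolated)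
Conditions: Cp2Zr(H)Cl, CH2Cl2, rt; solvent change to toluene; Me2Zn, −65 °C; 9, 0 °C; aq. NH4Cl
Reagents that add atoms: none
Why: Syn hydrozirconation should place zirconium on the methyl-bearing alkyne carbon, away from the quaternary cyclopropyl carbon, and zirconium-to-zinc transmetalation followed by carbonyl addition forms the C1–C2 bond and the E C2=C3 alkene; the non-basic alkenylzinc spares the enolisable aldehyde, and the new carbinol configuration is immaterial because it is oxidised next.

Step 7
Reactants: 12 (1E,5E)-8-[(tert-butyldimethylsilyl)oxy]-1-[2,2-dimethyl-1-(triethylsilyloxy)cyclopropyl]-2,6-dimethylocta-1,5-dien-3-ol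
Product: 13 (1E,5E)-8-[(tert-butyldimethylsilyl)oxy]-1-[2,2-dimethyl-1-(triethylsilyloxy)cyclopropyl]-2,6-dimethylocta-1,5-dien-3-one
Conditions: Dess–Martin periodinane, NaHCO3, CH2Cl2, 0 °C
Reagents that add atoms: none
Why: Dess–Martin oxidation of the allylic alcohol gives the α-methyl enone needed for reagent-controlled reduction.

Step 8
Reactants: 13 (1E,5E)-8-[(tert-butyldimethylsilyl)oxy]-1-[2,2-dimethyl-1-(triethylsilyloxy)cyclopropyl]-2,6-dimethylocta-1,5-dien-3-one
Product: 14 (1E,3R,5E)-8-[(tert-butyldimethylsilyl)oxy]-1-[2,2-dimethyl-1-(triethylsilyloxy)cyclopropyl]-2,6-dimethylocta-1,5-dien-3-ol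
Conditions: (S)-2-methyl-CBS-oxazaborolidine (0.5 equiv), catecholborane, toluene, −78 °C
Reagents that add atoms: none
Why: Corey–Bakshi–Shibata reduction, in which the α-methylalkenyl group acts as the large substituent and the CH2 group as the small one, so the (S)-catalyst should deliver hydride 1,2-selectively to give the (R)-carbinol (C1 of the target) by reagent control.

Step 9
Reactants: 14 (1E,3R,5E)-8-[(tert-butyldimethylsilyl)oxy]-1-[2,2-dimethyl-1-(triethylsilyloxy)cyclopropyl]-2,6-dimethylocta-1,5-dien-3-ol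
Product: 15 (1E,3R,5E)-8-[(tert-butyldimethylsilyl)oxy]-1-[2,2-dimethyl-1-(triethylsilyloxy)cyclopropyl]-2,6-dimethyl-3-[(triisopropylsilyl)oxy]octa-1,5-diene
Conditions: TIPSOTf, 2,6-lutidine, CH2Cl2, −78 °C to 0 °C
Reagents that add atoms: triisopropylsilyl trifluoromethanesulfonate CC(C)[Si](C(C)C)(C(C)C)OS(=O)(=O)C(F)(F)F
Why: Silylation with the bulky TIPS group gives an allylic ether that should survive the acidic step that follows and, unlike an allylic ester, is inert to zerovalent palladium.

Step 10
Reactants: 15 (1E,3R,5E)-8-[(tert-butyldimethylsilyl)oxy]-1-[2,2-dimethyl-1-(triethylsilyloxy)cyclopropyl]-2,6-dimethyl-3-[(triisopropylsilyl)oxy]octa-1,5-diene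
Product: 16 1-{(1E,3R,5E)-8-hydroxy-2,6-dimethyl-3-[(triisopropylsilyl)oxy]octa-1,5-dien-1-yl}-2,2-dimethylcyclopropan-1-ol
Conditions: HF·pyridine, pyridine, THF, 0 °C to rt
Reagents that add atoms: none
Why: Acidic fluoride should cleave the primary TBS ether and the triethylsilyl ether of the cyclopropanol much faster than the hindered secondary TIPS ether, and the pyridine buffer guards the alkenylcyclopropanol against acid-induced ring expansion.

Step 11
Reactants: 16 1-{(1E,3R,5E)-8-hydroxy-2,6-dimethyl-3-[(triisopropylsilyl)oxy]octa-1,5-dien-1-yl}-2,2-dimethylcyclopropan-1-ol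
Product: 17 1-{(1E,3R,5E)-8-bromo-2,6-dimethyl-3-[(triisopropylsilyl)oxy]octa-1,5-dien-1-yl}-2,2-dimethylcyclopropan-1-ol
Conditions: CBr4, PPh3, 2,6-lutidine, CH2Cl2, −20 °C
Reagents that add atoms: tetrabromomethane BrC(Br)(Br)Br
Why: Appel bromination, in which phosphonium activation should be confined to the unhindered primary alcohol while the tertiary cyclopropanol, flanked by a quaternary carbon, does not react at low temperature.

Step 12
Reactants: 17 1-{(1E,3R,5E)-8-bromo-2,6-dimethyl-3-[(triisopropylsilyl)oxy]octa-1,5-dien-1-yl}-2,2-dimethylcyclopropan-1-ol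
Product: 20 (2E,4R,6E)-3,7,11,11-tetramethyl-4-[(triisopropylsilyl)oxy]cycloundeca-2,6-dien-1-one, via alkylpalladium bromide 18 (not isolated), via palladacycle 19 (not isolated)
Conditions: Pd(PCy3)2 (15 mol %), Cs2CO3, degassed toluene, 60 °C, 17 added by syringe pump over 12 h to a final 0.002 M
Reagents that add atoms: none
Why: Proposed new method: zerovalent palladium should insert into the primary C–Br bond by SN2-type oxidative addition, the tethered cyclopropanol is then exchanged onto divalent palladium as its caesium alkoxide, and strain-driven β-carbon elimination cleaves the less substituted C–CH2 bond of the cyclopropane to give the 12-membered dialkylpalladacycle 19, from which C(sp3)–C(sp3) reductive elimination forms the C6–C7 bond; the closest known reactions are palladium-catalysed ring-opening cross-couplings of cyclopropanols with aryl and benzyl halides and palladium-catalysed alkyl–alkyl couplings of primary alkyl bromides with trialkylphosphine ligands. The 11-membered ring is therefore closed not by a direct end-to-end C–C attack but by reversible docking of the alkoxide oxygen on palladium, transfer of palladium from oxygen to carbon, and contraction of the palladacycle in the reductive elimination. No stereocentre is formed: the carbinol centre of the cyclopropanol (a mixture) is erased as it becomes the ketone carbon, and the silyloxy-bearing centre and both E alkenes are not touched because no radical or enolisable intermediate lies on the path. The step needs regioselective ring cleavage (C–CH2 over C–CMe2), which the preference of β-carbon elimination for the less hindered bond should secure, and it needs to avoid β-hydride elimination, which is impossible on the homoenolate side (the carbon next to the palladium-bound CH2 is quaternary) and is slowed on the other side by the bulky electron-rich phosphine. Ring closure over oligomerisation is sought by slow addition at high dilution and is helped by the two E trisubstituted alkenes and the gem-dimethyl group, which remove rotors from the chain.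

Step 13
Reactants: 20 (2E,4R,6E)-3,7,11,11-tetramethyl-4-[(triisopropylsilyl)oxy]cycloundeca-2,6-dien-1-one
Product: 21 (2E,4R,6E)-4-hydroxy-3,7,11,11-tetramethylcycloundeca-2,6-dien-1-one
Conditions: TBAF, AcOH, THF, 0 °C to rt
Reagents that add atoms: none
Why: Fluoride desilylation buffered with acetic acid should free the allylic alcohol without base-induced isomerisation of the γ-hydroxy enone, and the E geometry keeps the hydroxyl from reaching the ketone.

Step 14
Reactants: 21 (2E,4R,6E)-4-hydroxy-3,7,11,11-tetramethylcycloundeca-2,6-dien-1-one; 22 4-[(tert-butyldimethylsilyl)oxy]benzoic acid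
Product: 23 (1R,2E,9E)-2,5,5,9-tetramethyl-4-oxocycloundeca-2,9-dien-1-yl 4-[(tert-butyldimethylsilyl)oxy]benzoate
Conditions: DCC, DMAP (cat.), CH2Cl2, 0 °C to rt
Reagents that add atoms: none
Why: Steglich esterification acylates the only hydroxyl group with retention at C1, since the C–O bond of the carbinol is not broken.

Step 15
Reactants: 23 (1R,2E,9E)-2,5,5,9-tetramethyl-4-oxocycloundeca-2,9-dien-1-yl 4-[(tert-butyldimethylsilyl)oxy]benzoate
Product: 24 (1R,2E,4R,9E)-4-hydroxy-2,5,5,9-tetramethylcycloundeca-2,9-dien-1-yl 4-[(tert-butyldimethylsilyl)oxy]benzoate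
Conditions: (S)-2-methyl-CBS-oxazaborolidine (1.0 equiv), catecholborane, toluene/CH2Cl2, −78 °C
Reagents that add atoms: none
Why: Corey–Bakshi–Shibata reduction, in which the quaternary C5 side is taken as the large group and the α-unsubstituted alkenyl side as the small one, so the (S)-catalyst should give the (4R)-alcohol 1,2-selectively by reagent control while the aryl ester is left alone at −78 °C.

Step 16
Reactants: 24 (1R,2E,4R,9E)-4-hydroxy-2,5,5,9-tetramethylcycloundeca-2,9-dien-1-yl 4-[(tert-butyldimethylsilyl)oxy]benzoate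
Product: 25 (1R,2E,4R,9E)-4-hydroxy-2,5,5,9-tetramethylcycloundeca-2,9-dien-1-yl 4-hydroxybenzoate
Conditions: TBAF, AcOH, THF, 0 °C
Reagents that add atoms: none
Why: Buffered fluoride should cleave the aryl silyl ether within minutes and leave the allylic ester and allylic alcohol untouched.

**Compound list**

1 | 1-propynylmagnesium bromide | CC#C[Mg]Br | starting material
2 | N-methoxy-N-methylisobutyramide | CC(C)C(=O)N(C)OC | starting material
3 | 2-methylhex-4-yn-3-one | CC#CC(=O)C(C)C | intermediate
4 | triethyl[(2-methylhex-2-en-4-yn-3-yl)oxy]silane | CC#CC(O[Si](CC)(CC)CC)=C(C)C | intermediate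
5 | {[2,2-dimethyl-1-(prop-1-yn-1-yl)cyclopropyl]oxy}triethylsilane (racemic) | CC#CC1(O[Si](CC)(CC)CC)CC1(C)C | intermediate
6 | tert-butyl(but-3-yn-1-yloxy)dimethylsilane | C#CCCO[Si](C)(C)C(C)(C)C | starting material
7 | (E)-{4-[(tert-butyldimethylsilyl)oxy]-2-methylbut-1-en-1-yl}dimethylalane | C[Al](C)/C=C(C)/CCO[Si](C)(C)C(C)(C)C | intermediate
8 | (E)-6-[(tert-butyldimethylsilyl)oxy]-4-methylhex-3-en-1-ol | OCC/C=C(C)/CCO[Si](C)(C)C(C)(C)C | intermediate
9 | (E)-6-[(tert-butyldimethylsilyl)oxy]-4-methylhex-3-enal | O=CC/C=C(C)/CCO[Si](C)(C)C(C)(C)C | intermediate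
10 | chloro{(E)-1-[2,2-dimethyl-1-(triethylsilyloxy)cyclopropyl]prop-1-en-2-yl}zirconocene | CC[Si](CC)(CC)OC1(CC1(C)C)/C=C(C)/[Zr](Cl)(C1C=CC=C1)C1C=CC=C1 | intermediate
11 | {(E)-1-[2,2-dimethyl-1-(triethylsilyloxy)cyclopropyl]prop-1-en-2-yl}(methyl)zinc | CC[Si](CC)(CC)OC1(CC1(C)C)/C=C(C)/[Zn]C | intermediate
12 | (1E,5E)-8-[(tert-butyldimethylsilyl)oxy]-1-[2,2-dimethyl-1-(triethylsilyloxy)cyclopropyl]-2,6-dimethylocta-1,5-dien-3-ol (mixture at C3 and at the cyclopropane carbon) | CC[Si](CC)(CC)OC1(CC1(C)C)/C=C(C)/C(O)C/C=C(C)/CCO[Si](C)(C)C(C)(C)C | intermediate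
13 | (1E,5E)-8-[(tert-butyldimethylsilyl)oxy]-1-[2,2-dimethyl-1-(triethylsilyloxy)cyclopropyl]-2,6-dimethylocta-1,5-dien-3-one | CC[Si](CC)(CC)OC1(CC1(C)C)/C=C(C)/C(=O)C/C=C(C)/CCO[Si](C)(C)C(C)(C)C | intermediate
14 | (1E,3R,5E)-8-[(tert-butyldimethylsilyl)oxy]-1-[2,2-dimethyl-1-(triethylsilyloxy)cyclopropyl]-2,6-dimethylocta-1,5-dien-3-ol | CC[Si](CC)(CC)OC1(CC1(C)C)/C=C(C)/[C@H](O)C/C=C(C)/CCO[Si](C)(C)C(C)(C)C | intermediate
15 | (1E,3R,5E)-8-[(tert-butyldimethylsilyl)oxy]-1-[2,2-dimethyl-1-(triethylsilyloxy)cyclopropyl]-2,6-dimethyl-3-[(triisopropylsilyl)oxy]octa-1,5-diene | CC[Si](CC)(CC)OC1(CC1(C)C)/C=C(C)/[C@H](O[Si](C(C)C)(C(C)C)C(C)C)C/C=C(C)/CCO[Si](C)(C)C(C)(C)C | intermediate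
16 | 1-{(1E,3R,5E)-8-hydroxy-2,6-dimethyl-3-[(triisopropylsilyl)oxy]octa-1,5-dien-1-yl}-2,2-dimethylcyclopropan-1-ol | OC1(CC1(C)C)/C=C(C)/[C@H](O[Si](C(C)C)(C(C)C)C(C)C)C/C=C(C)/CCO | intermediate
17 | 1-{(1E,3R,5E)-8-bromo-2,6-dimethyl-3-[(triisopropylsilyl)oxy]octa-1,5-dien-1-yl}-2,2-dimethylcyclopropan-1-ol | OC1(CC1(C)C)/C=C(C)/[C@H](O[Si](C(C)C)(C(C)C)C(C)C)C/C=C(C)/CCBr | intermediate
18 | bromo{(3E,6R,7E)-8-(1-hydroxy-2,2-dimethylcyclopropyl)-3,7-dimethyl-6-[(triisopropylsilyl)oxy]octa-3,7-dien-1-yl}bis(tricyclohexylphosphine)palladium (oxidative-addition complex) | OC1(CC1(C)C)/C=C(C)/[C@H](O[Si](C(C)C)(C(C)C)C(C)C)C/C=C(C)/CC[Pd-2](Br)([P+](C2CCCCC2)(C2CCCCC2)C2CCCCC2)[P+](C2CCCCC2)(C2CCCCC2)C2CCCCC2 | intermediate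
19 | 12-membered dialkylpalladacycle: palladium (one PCy3) bonded to the CH2 next to CMe2 and to the terminal CH2 of the dienyl chain of the ring-opened ketone | O=C1/C=C(C)/[C@H](O[Si](C(C)C)(C(C)C)C(C)C)C/C=C(C)/CC[Pd-]([P+](C2CCCCC2)(C2CCCCC2)C2CCCCC2)CC1(C)C | intermediate
20 | (2E,4R,6E)-3,7,11,11-tetramethyl-4-[(triisopropylsilyl)oxy]cycloundeca-2,6-dien-1-one | O=C1/C=C(C)/[C@H](O[Si](C(C)C)(C(C)C)C(C)C)C/C=C(C)/CCCC1(C)C | intermediate
21 | (2E,4R,6E)-4-hydroxy-3,7,11,11-tetramethylcycloundeca-2,6-dien-1-one | O=C1/C=C(C)/[C@H](O)C/C=C(C)/CCCC1(C)C | intermediate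
22 | 4-[(tert-butyldimethylsilyl)oxy]benzoic acid | OC(=O)c1ccc(O[Si](C)(C)C(C)(C)C)cc1 | starting material
23 | (1R,2E,9E)-2,5,5,9-tetramethyl-4-oxocycloundeca-2,9-dien-1-yl 4-[(tert-butyldimethylsilyl)oxy]benzoate | O=C1/C=C(C)/[C@H](OC(=O)c2ccc(O[Si](C)(C)C(C)(C)C)cc2)C/C=C(C)/CCCC1(C)C | intermediate
24 | (1R,2E,4R,9E)-4-hydroxy-2,5,5,9-tetramethylcycloundeca-2,9-dien-1-yl 4-[(tert-butyldimethylsilyl)oxy]benzoate | O[C@@H]1/C=C(C)/[C@H](OC(=O)c2ccc(O[Si](C)(C)C(C)(C)C)cc2)C/C=C(C)/CCCC1(C)C | intermediate
25 | (1R,2E,4R,9E)-4-hydroxy-2,5,5,9-tetramethylcycloundeca-2,9-dien-1-yl 4-hydroxybenzoate | O[C@@H]1/C=C(C)/[C@H](OC(=O)c2ccc(O)cc2)C/C=C(C)/CCCC1(C)C | target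

**Totals**

Total step count: 16. Longest linear sequence: 14 steps (steps 1–3 and 6–16).

**Steps most likely to fail**

1. Step 12 (new method). What may go wrong: intermolecular alkoxide exchange and coupling leading to oligomers; β-hydride elimination of the alkylpalladium bromide before the cyclopropanol docks; base-mediated O-alkylation of the cyclopropanol by the bromide. Fallback with known chemistry (ring-closing metathesis at the same C6–C7 position, then saturation), setting out from aldehyde 9 and coming back at 20: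
   - 2-Butynal diethyl acetal is hydrozirconated (Cp2Zr(H)Cl), transmetalated (Me2Zn) and added to 9 as in step 6 to give the acetal alcohol F1.
   - As in steps 7–9, F1 is oxidised (Dess–Martin) to the enone F2, reduced with the (S)-CBS catalyst to the (R)-alcohol F3 and silylated to the TIPS ether F4.
   - Aqueous acid (PPTS, acetone/H2O) removes the acetal and the primary TBS group to give the hydroxy enal F5.
   - Prenyl bromide with indium metal (THF/H2O; γ-attack, 1,2-addition) gives the reverse-prenylated diol F6.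
   - Dess–Martin oxidation of both hydroxyls gives the keto aldehyde F7, and Ph3P=CH2 (from Ph3PCH3Br and KN(SiMe3)2, −78 °C) methylenates the aldehyde only to give the tetraenone F8.
   - Ring-closing metathesis of the two monosubstituted alkenes (second-generation Hoveyda–Grubbs catalyst, toluene, 80 °C, 0.001 M) should give the macrocyclic trienone F9.
   - Diimide (2-nitrobenzenesulfonylhydrazide, Et3N) should saturate only the new disubstituted C=C and deliver 20.

2. Step 15. What may go wrong: poor facial selectivity, if the macrocycle's own conformational bias opposes the catalyst or if the alkenyl side rather than the quaternary side behaves as the large group. Fallback, setting out from 23 and coming back at 24: Luche reduction (NaBH4, CeCl3·7H2O, MeOH, −78 °C) under substrate control gives 24 together with its C4 epimer, the (1R,4S)-alcohol F10. The two are separated by chromatography, and F10 is returned to 23 by MnO2 oxidation and recycled.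

3. Step 6. What may go wrong: slow alkenyl transfer from the hindered trisubstituted alkenylzinc, so that methyl transfer to the aldehyde or loss of the aldehyde competes. Fallback, setting out from 5 and coming back at 12: the alkenylzirconocene from 5 is quenched with I2 to give the vinyl iodide F11, which can be purified and checked for regiochemistry. F11 is then coupled with 9 by the Nozaki–Hiyama–Kishi reaction (CrCl2, NiCl2 cat., DMSO/THF, rt), which tolerates the enolisable aldehyde.

**Further compounds**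

F1 | step 12 | (2E,6E)-9-[(tert-butyldimethylsilyl)oxy]-1,1-diethoxy-3,7-dimethylnona-2,6-dien-4-ol | CCOC(OCC)/C=C(C)/C(O)C/C=C(C)/CCO[Si](C)(C)C(C)(C)C
F2 | step 12 | (2E,6E)-9-[(tert-butyldimethylsilyl)oxy]-1,1-diethoxy-3,7-dimethylnona-2,6-dien-4-one | CCOC(OCC)/C=C(C)/C(=O)C/C=C(C)/CCO[Si](C)(C)C(C)(C)C
F3 | step 12 | (2E,4R,6E)-9-[(tert-butyldimethylsilyl)oxy]-1,1-diethoxy-3,7-dimethylnona-2,6-dien-4-ol | CCOC(OCC)/C=C(C)/[C@H](O)C/C=C(C)/CCO[Si](C)(C)C(C)(C)C
F4 | step 12 | (2E,4R,6E)-9-[(tert-butyldimethylsilyl)oxy]-1,1-diethoxy-3,7-dimethyl-4-[(triisopropylsilyl)oxy]nona-2,6-diene | CCOC(OCC)/C=C(C)/[C@H](O[Si](C(C)C)(C(C)C)C(C)C)C/C=C(C)/CCO[Si](C)(C)C(C)(C)C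
F5 | step 12 | (2E,4R,6E)-9-hydroxy-3,7-dimethyl-4-[(triisopropylsilyl)oxy]nona-2,6-dienal | O=C/C=C(C)/[C@H](O[Si](C(C)C)(C(C)C)C(C)C)C/C=C(C)/CCO
F6 | step 12 | (3E,6R,7E)-3,7,10,10-tetramethyl-6-[(triisopropylsilyl)oxy]dodeca-3,7,11-triene-1,9-diol (both C9 epimers) | C=CC(C)(C)C(O)/C=C(C)/[C@H](O[Si](C(C)C)(C(C)C)C(C)C)C/C=C(C)/CCO
F7 | step 12 | (3E,6R,7E)-3,7,10,10-tetramethyl-9-oxo-6-[(triisopropylsilyl)oxy]dodeca-3,7,11-trienal | C=CC(C)(C)C(=O)/C=C(C)/[C@H](O[Si](C(C)C)(C(C)C)C(C)C)C/C=C(C)/CC=O
F8 | step 12 | (5E,7R,9E)-3,3,6,10-tetramethyl-7-[(triisopropylsilyl)oxy]trideca-1,5,9,12-tetraen-4-one | C=CC(C)(C)C(=O)/C=C(C)/[C@H](O[Si](C(C)C)(C(C)C)C(C)C)C/C=C(C)/CC=C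
F9 | step 12 | (2E,4R,6E)-3,7,11,11-tetramethyl-4-[(triisopropylsilyl)oxy]cycloundeca-2,6,9-trien-1-one (C9=C10 as E/Z mixture) | O=C1/C=C(C)/[C@H](O[Si](C(C)C)(C(C)C)C(C)C)C/C=C(C)/CC=CC1(C)C
F10 | step 15 | (1R,2E,4S,9E)-4-hydroxy-2,5,5,9-tetramethylcycloundeca-2,9-dien-1-yl 4-[(tert-butyldimethylsilyl)oxy]benzoate | O[C@H]1/C=C(C)/[C@H](OC(=O)c2ccc(O[Si](C)(C)C(C)(C)C)cc2)C/C=C(C)/CCCC1(C)C
F11 | step 6 | triethyl({1-[(E)-2-iodoprop-1-en-1-yl]-2,2-dimethylcyclopropyl}oxy)silane | CC[Si](CC)(CC)OC1(CC1(C)C)/C=C(C)/I
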